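# Proposed synthesis of 5,7,2',4'-tetrahydroxy-6-(3-hydroxy-3-methylbutyl)flavone (19)

## Analysis of the target

Target 19 is a flavone: a 4H-chromen-4-one (benzo ring A fused to pyranone ring C) with a 2,4-dihydroxyphenyl ring B on C2, hydroxyls on C5 and C7, and a 3-hydroxy-3-methylbutyl chain on C6. It has no stereocenter and no stereogenic double bond, so the problem is one of constitution only. The sensitive groups are the four phenols, the tertiary alcohol and the pyranone. The phenols make ring A (phloroglucinol type) and ring B (resorcinol type) prone to oxidation and electrophilic substitution. The tertiary alcohol ionizes under acid and then dehydrates or cyclizes onto O5 or O7 to a dimethylchroman. The pyranone is opened at C2 by strong nucleophiles. The difficulty is regiochemical: the chain must sit on C6 and not on C8, although three oxygens activate both positions, and five hydroxyls of three kinds must be kept apart up to a non-acidic last step. The strategy rests on ring B, which carries oxygen on C2' and C4', hydrogen on C3', C5' and C6', and is joined to ring C only through C1'–C2. A 1,1,3-trioxygenated butadiene (C2'–C3'–C4'–C5') leaves exactly this pattern when it adds to a two-carbon alkyne unit (C1', C6') on C2 and the adduct aromatizes. A second useful feature is that ring A is symmetric until ring C closes, so a symmetric acetophenone can give a chromone whose single free hydroxyl on C5 then directs substitution to C6.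

## Retrosynthetic reasoning

**19 to 18.** The last step should be reductive and neutral because of the acid-labile tertiary alcohol. No skeletal bond is cut: 19 is traced to alkynol 18, in which the two chain carbons next to C6 form a triple bond and O5, O7 and O2' carry benzyl groups. The forward step must saturate the alkyne and cleave three benzylic C–O bonds in one operation without touching C2=C3.

**18 to 16 and 17.** The C6–C(sp) bond is cut. An aryl iodide plus a terminal alkyne is the most dependable way to attach the five-carbon chain with its carbinol already in place, and 2-methylbut-3-yn-2-ol 17 is commercial. The iodine of iodoflavone 16 defines C6. In 16 the neighbouring O5 is benzylated, so the coupled alkyne has no free ortho hydroxyl to cyclize onto.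

**16 to 10 and 13 (key disconnection).** Both C1'–C2' and C5'–C6' are cut, so ring B disappears altogether. What remains is the ethynyl group of 2-ethynylchromone 10 (C1' and C6') and the acyclic diene 13 (C2' to C5'). Cutting C2–C1' instead, or opening ring C, would need a preformed, differentially protected ring-B building block. Here the 2',4'-oxygen pattern comes from the diene, and O2' (benzyl) and O4' (free) arrive differentiated. The iodine is carried through on 10 as a spectator, so no electrophilic substitution is needed once the electron-rich ring B exists. The forward reaction has to deliver the right regiochemistry (benzyloxy ortho, hydroxyl para to C1') and aromatize.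

**13 to 12 to 11.** Two O–Si bonds are cut in turn. Diene 13 is the bis-silyl dienol ether of benzyl acetoacetate 11, reached through the mono-silyl enol ether 12.

**10 to 9 to 8 to 7.** The alkyne carbon C6' is removed, leading back to aldehyde 9 (one-carbon homologation forward). The aldehyde comes from ester 7 through alcohol 8, because the ester is the oxidation level that the chromone ring synthesis delivers and its reduction is chemoselective.

**7 to 6 to 5.** The O5–benzyl bond and then the C6–I bond are cut. Iodination is placed at chromone ester 5 for two reasons: ring A is then the only arene in the molecule, and its free, chelated 5-hydroxyl has C6 as its only open ortho position. Benzylation follows the iodination, since a 5-alkoxy group would send the electrophile to C8.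

**5 to 2 and 3, then 2 to 1.** Ring C is opened at O1–C2 and C2–C3, giving 4-O-benzylphloroacetophenone 2 and diethyl oxalate 3. The two phenols of 2 are equivalent, so ring closure can give only one chromone and the other hydroxyl becomes the 5-OH. Compound 2 is the mono-benzyl ether of 2',4',6'-trihydroxyacetophenone 1.

## Alternatives that were turned down

**Alternative 1:** Disconnection of C4a–C5, so that ring A is formed last by folding a polyketide chain that hangs on a finished 2-aryl-4-pyranone. The precursor would be the β-keto ester A1, with the side chain on the carbon between ketone and ester. In the forward step, base would generate a dienolate extending through the pyranone, the pyranone carbon destined to be C4a would acylate with the terminal ester, and enolization would give flavone A2. In its favour, the chain is on C6 by construction, with no halogenation, no cross-coupling and no C6/C8 question, and ring B arrives complete. On this point it is stronger than the chosen route. Against it, the most acidic hydrogen of A1 lies between the ketone and the ester. Removing it makes the ester part of an enolate, a very poor acceptor for the Claisen closure, and the nucleophilic site on the pyranone side then has to be generated as a further anion. Retro-Claisen cleavage of the substituted β-keto ester competes. A1 also needs a long linear assembly, and A2 carries two kinds of protecting groups, so two deprotections follow. The chosen route offers cheap, robust fragments, a thermal pericyclic key step whose regiochemistry follows from polarization, and only two steps after it.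

**Alternative 2:** Disconnection of C4–C4a, closing ring C last by intramolecular acylation. The precursor is the (Z)-aryloxyacrylic acid A3. Activating its carboxyl group as an acylating species lets it attack the ortho carbon of the symmetric 3,5-dioxygenated aryloxy ring and gives the tetrabenzyl flavone A4. In its favour, the ring closure is of a well-established type on a very nucleophilic ring with two equivalent ortho positions, and the assembly is convergent. In precedent it is clearly stronger than the chosen key step. Against it, A4 has no handle on C6. After the key step the route would still have to free O5 selectively, iodinate ring A in the presence of the electron-rich ring B, couple next to a free hydroxyl and reduce, which is four to five further steps with their own selectivity problems. Strong electrophilic activation in the presence of four benzyl ethers invites debenzylation and benzyl transfer to the rings, and only the Z isomer can cyclize. The chosen route settles C6 before ring B exists and needs two steps after the key step.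

**Alternative 3:** Disconnection of four ring-A bonds (C8–C8a, C5–C6, C7–C8, C4a–C5), building ring A onto a pyranone. The precursors are the pyranonyl diazo ketone A5 and the siloxyalkyne A6, which carries the chain. Irradiation would trigger a Wolff rearrangement of A5 to a pyranonyl ketene. Cycloaddition (2+2) with A6, four-electron opening of the cyclobutenone and six-electron closure onto the pyranone double bond would then give phenol A7 after tautomerization. In its favour, it is the most convergent plan, and the alkyne polarity fixes both the chain position and the O5/O7 differentiation. In convergence and in certainty of ring-A regiochemistry it is stronger than the chosen route. Against it, A5 needs a pyranone carboxylic acid and hazardous diazo chemistry, and A6 needs a multi-step ynolate synthesis and is hydrolytically fragile. The 2-aryl-4-pyranone chromophore absorbs where the diazo ketone must be excited and can itself photoisomerize. The electrocyclization has to engage a vinylogous-ester double bond, and three kinds of protecting groups require two deprotections. The chosen route uses one protecting group type, inexpensive starting materials and a purely thermal key step with a fallback in known chemistry.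

Key step: step 10

## Route

Assumption: enol silyl ether 12 is taken as an E/Z mixture and adduct 14 as a racemate. Neither element reaches the target, so their SMILES carry no stereodescriptors.

**Step 1**
Reactants: 1 2',4',6'-trihydroxyacetophenone
Product: 2 1-[4-(benzyloxy)-2,6-dihydroxyphenyl]ethanone
Conditions: BnBr (1.0 equiv), K2CO3 (1.0 equiv), DMF, 0 °C to rt
Reagents that add atoms: benzyl bromide, BrCc1ccccc1
Why: Williamson ether synthesis; the 4-hydroxyl is the only one not hydrogen-bonded to the acetyl carbonyl and is the most acidic, so one equivalent of electrophile should react there first.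

**Step 2**
Reactants: 2 1-[4-(benzyloxy)-2,6-dihydroxyphenyl]ethanone; 3 diethyl oxalate
Product: 5 ethyl 7-(benzyloxy)-5-hydroxy-4-oxo-4H-chromene-2-carboxylate, via diketo ester 4 (not isolated)
Conditions: NaOEt (3.5 equiv), EtOH–THF, 0 to 60 °C; then HCl (excess), EtOH, 70 °C
Reagents that add atoms: none
Why: Crossed Claisen condensation of the methyl ketone enolate with the non-enolizable oxalate, then acid-catalysed cyclodehydration to the chromone-2-carboxylate. The two phenols of 2 are equivalent, so only one chromone can form and the other hydroxyl becomes the chelated 5-OH.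

**Step 3**
Reactants: 5 ethyl 7-(benzyloxy)-5-hydroxy-4-oxo-4H-chromene-2-carboxylate
Product: 6 ethyl 7-(benzyloxy)-5-hydroxy-6-iodo-4-oxo-4H-chromene-2-carboxylate
Conditions: BnMe3N·ICl2 (1.05 equiv), CaCO3, CH2Cl2–MeOH, rt
Reagents that add atoms: benzyltrimethylammonium dichloroiodate, C[N+](C)(C)Cc1ccccc1.Cl[I-]Cl
Why: Electrophilic aromatic iodination of a phenol; under these weakly basic conditions the reagent attacks free phenols ortho to the hydroxyl, and C6 is the only open ortho position of the 5-OH. Ring A is the only arene present at this stage.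

**Step 4**
Reactants: 6 ethyl 7-(benzyloxy)-5-hydroxy-6-iodo-4-oxo-4H-chromene-2-carboxylate
Product: 7 ethyl 5,7-bis(benzyloxy)-6-iodo-4-oxo-4H-chromene-2-carboxylate
Conditions: BnBr, K2CO3, n-Bu4NI (cat.), DMF, 60 °C
Reagents that add atoms: benzyl bromide, BrCc1ccccc1
Why: Williamson ether synthesis on the ortho-iodophenol, whose acidity is raised by the iodine. The ether removes the acidic proton before the silyl dienol ether chemistry and prevents furan annulation of the ortho-alkynylphenol in step 11.

**Step 5**
Reactants: 7 ethyl 5,7-bis(benzyloxy)-6-iodo-4-oxo-4H-chromene-2-carboxylate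
Product: 8 5,7-bis(benzyloxy)-2-(hydroxymethyl)-6-iodo-4H-chromen-4-one
Conditions: NaBH4, MeOH–THF, 0 °C
Reagents that add atoms: none
Why: Chemoselective borohydride reduction; the C2 ester is activated by the ring oxygen and the enone, while the C4 carbonyl is a vinylogous ester deactivated by O5 and O7, and the aryl iodide is inert.

**Step 6**
Reactants: 8 5,7-bis(benzyloxy)-2-(hydroxymethyl)-6-iodo-4H-chromen-4-one
Product: 9 5,7-bis(benzyloxy)-6-iodo-4-oxo-4H-chromene-2-carbaldehyde
Conditions: Dess–Martin periodinane, CH2Cl2, rt
Reagents that add atoms: none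
Why: Dess–Martin oxidation of a primary allylic-type alcohol under neutral conditions; it should stop at the aldehyde and leave the benzyl ethers and the iodide alone.

**Step 7**
Reactants: 9 5,7-bis(benzyloxy)-6-iodo-4-oxo-4H-chromene-2-carbaldehyde
Product: 10 5,7-bis(benzyloxy)-2-ethynyl-6-iodo-4H-chromen-4-one
Conditions: dimethyl (1-diazo-2-oxopropyl)phosphonate, K2CO3, MeOH–THF, 0 °C to rt
Reagents that add atoms: dimethyl (1-diazo-2-oxopropyl)phosphonate, COP(=O)(OC)C(=[N+]=[N-])C(C)=O
Why: Seyferth–Gilbert homologation in the Ohira–Bestmann variant; the diazomethylphosphonate anion adds to the aldehyde, cycloelimination and loss of N2 give an alkylidene carbene, and a 1,2-hydrogen shift gives the terminal alkyne. The aldehyde is far more electrophilic than the pyranone, and C3 is an enol-ether β-carbon, so the conjugate addition of methanol that troubles simple enals is not expected.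

**Step 8**
Reactants: 11 benzyl acetoacetate
Product: 12 benzyl 3-(trimethylsilyloxy)but-2-enoate
Conditions: Me3SiCl, Et3N, toluene, rt
Reagents that add atoms: chlorotrimethylsilane, C[Si](C)(C)Cl
Why: O-silylation of the β-keto ester enol under amine base gives the silyl enol ether.

**Step 9**
Reactants: 12 benzyl 3-(trimethylsilyloxy)but-2-enoate
Product: 13 (1Z)-1-(benzyloxy)-1,3-bis(trimethylsilyloxy)buta-1,3-diene
Conditions: LiN(iPr)2, THF, −78 °C; Me3SiCl, −78 °C to rt
Reagents that add atoms: chlorotrimethylsilane, C[Si](C)(C)Cl
Why: γ-Deprotonation gives the extended ester dienolate, which is silylated on oxygen to the 1-alkoxy-1,3-bis(silyloxy)diene; the ketene acetal geometry has no consequence because it is lost on aromatization.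

**Step 10**
Reactants: 10 5,7-bis(benzyloxy)-2-ethynyl-6-iodo-4H-chromen-4-one; 13 (1Z)-1-(benzyloxy)-1,3-bis(trimethylsilyloxy)buta-1,3-diene
Product: 16 5,7-bis(benzyloxy)-2-[2-(benzyloxy)-4-hydroxyphenyl]-6-iodo-4H-chromen-4-one, via cyclohexadiene adduct 14 (not isolated), via aryl silyl ether 15 (not isolated)
Conditions: 13 (3 equiv), toluene, 110 °C, sealed tube; then 1 M HCl, THF–MeOH, rt
Reagents that add atoms: none
Why: Proposed new method: a thermal Diels–Alder reaction between the electron-rich diene 13 and the alkyne of 10, whose terminal carbon is the far end of the O=C4–C3=C2–C≡C acceptor chain and therefore the electrophilic one; the closest known reaction type is the cycloaddition–aromatization of 1-alkoxy-1,3-bis(silyloxy)butadienes and 1,1-dialkoxy-3-silyloxybutadienes with alkynones and alkynoates, which gives 2-alkoxy-4-hydroxyaryl ketones and esters. Ring B closes by a (4+2) cycloaddition, either concerted and asynchronous or stepwise through a vinylogous Mukaiyama–Michael addition followed by ring closure; in both cases the nucleophilic CH2 terminus of the diene bonds to the terminal alkyne carbon (C5'–C6') and the ketene acetal carbon bonds to the internal alkyne carbon (C1'–C2'). Adduct 14 is a 1,4-cyclohexadiene with a mixed ketal on C2' and a CH2 on C5'; 1,4-elimination of trimethylsilanol across these positions aromatizes it to 15, and the acidic work-up cleaves the aryl silyl ether to 16. No stereocenter is formed that persists, since the ketal carbon of 14 is destroyed on aromatization. The selectivity needed is regiochemical (benzyloxy ortho and hydroxyl para to C1') and is secured by the matched polarization of the two partners. The alkyne is preferred over C2=C3 because attack on the endocyclic bond would break the vinylogous ester conjugation. The ring oxygen donates into C2 and makes the alkyne a weaker dienophile than a simple ynone, hence the excess of diene and the heating. If the adduct lost the benzyloxy group in place of the silyloxy group, the 2'-hydroxy analogue would form, and steps 11 and 12 would carry it to the same target.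

**Step 11**
Reactants: 16 5,7-bis(benzyloxy)-2-[2-(benzyloxy)-4-hydroxyphenyl]-6-iodo-4H-chromen-4-one; 17 2-methylbut-3-yn-2-ol
Product: 18 5,7-bis(benzyloxy)-2-[2-(benzyloxy)-4-hydroxyphenyl]-6-(3-hydroxy-3-methylbut-1-yn-1-yl)-4H-chromen-4-one
Conditions: Pd(PPh3)2Cl2 (5 mol %), CuI (10 mol %), Et3N, DMF, 60 °C
Reagents that add atoms: none
Why: Sonogashira coupling; the C6–I bond adds oxidatively to zerovalent palladium formed in situ, the copper acetylide of 17 transmetalates and reductive elimination forms the C6–C(sp) bond. Both oxygens flanking C6 are benzylated, so the product cannot cyclize to a furan, and the free 4'-phenol and the tertiary alcohol are tolerated.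

**Step 12**
Reactants: 18 5,7-bis(benzyloxy)-2-[2-(benzyloxy)-4-hydroxyphenyl]-6-(3-hydroxy-3-methylbut-1-yn-1-yl)-4H-chromen-4-one
Product: 19 5,7-dihydroxy-2-(2,4-dihydroxyphenyl)-6-(3-hydroxy-3-methylbutyl)-4H-chromen-4-one
Conditions: H2 (1 atm), Pd/C (10 % Pd), EtOAc–MeOH, rt
Reagents that add atoms: none
Why: Heterogeneous catalytic hydrogenation saturates the alkyne and hydrogenolyses the three benzyl ethers in one neutral operation. The C2=C3 bond, a vinylogous ester conjugated with both rings, and the tertiary alcohol should remain untouched at 1 atm and rt.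

## Compound list

1 | 2',4',6'-trihydroxyacetophenone | CC(=O)c1c(O)cc(O)cc1O | starting material
2 | 1-[4-(benzyloxy)-2,6-dihydroxyphenyl]ethanone | CC(=O)c1c(O)cc(OCc2ccccc2)cc1O | intermediate
3 | diethyl oxalate | CCOC(=O)C(=O)OCC | starting material
4 | ethyl 4-[4-(benzyloxy)-2,6-dihydroxyphenyl]-2,4-dioxobutanoate | CCOC(=O)C(=O)CC(=O)c1c(O)cc(OCc2ccccc2)cc1O | intermediate
5 | ethyl 7-(benzyloxy)-5-hydroxy-4-oxo-4H-chromene-2-carboxylate | CCOC(=O)c1cc(=O)c2c(O)cc(OCc3ccccc3)cc2o1 | intermediate
6 | ethyl 7-(benzyloxy)-5-hydroxy-6-iodo-4-oxo-4H-chromene-2-carboxylate | CCOC(=O)c1cc(=O)c2c(O)c(I)c(OCc3ccccc3)cc2o1 | intermediate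
7 | ethyl 5,7-bis(benzyloxy)-6-iodo-4-oxo-4H-chromene-2-carboxylate | CCOC(=O)c1cc(=O)c2c(OCc3ccccc3)c(I)c(OCc3ccccc3)cc2o1 | intermediate
8 | 5,7-bis(benzyloxy)-2-(hydroxymethyl)-6-iodo-4H-chromen-4-one | OCc1cc(=O)c2c(OCc3ccccc3)c(I)c(OCc3ccccc3)cc2o1 | intermediate
9 | 5,7-bis(benzyloxy)-6-iodo-4-oxo-4H-chromene-2-carbaldehyde | O=Cc1cc(=O)c2c(OCc3ccccc3)c(I)c(OCc3ccccc3)cc2o1 | intermediate
10 | 5,7-bis(benzyloxy)-2-ethynyl-6-iodo-4H-chromen-4-one | C#Cc1cc(=O)c2c(OCc3ccccc3)c(I)c(OCc3ccccc3)cc2o1 | intermediate
11 | benzyl acetoacetate | CC(=O)CC(=O)OCc1ccccc1 | starting material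
12 | benzyl 3-(trimethylsilyloxy)but-2-enoate (E/Z mixture) | CC(O[Si](C)(C)C)=CC(=O)OCc1ccccc1 | intermediate
13 | (1Z)-1-(benzyloxy)-1,3-bis(trimethylsilyloxy)buta-1,3-diene | C=C(O[Si](C)(C)C)/C=C(/OCc1ccccc1)O[Si](C)(C)C | intermediate
14 | 5,7-bis(benzyloxy)-2-[6-(benzyloxy)-4,6-bis(trimethylsilyloxy)cyclohexa-1,4-dien-1-yl]-6-iodo-4H-chromen-4-one (racemic) | O=c1cc(C3=CCC(O[Si](C)(C)C)=CC3(OCc4ccccc4)O[Si](C)(C)C)oc2cc(OCc3ccccc3)c(I)c(OCc3ccccc3)c12 | intermediate
15 | 5,7-bis(benzyloxy)-2-[2-(benzyloxy)-4-(trimethylsilyloxy)phenyl]-6-iodo-4H-chromen-4-one | C[Si](C)(C)Oc1ccc(-c2cc(=O)c3c(OCc4ccccc4)c(I)c(OCc4ccccc4)cc3o2)c(OCc2ccccc2)c1 | intermediate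
16 | 5,7-bis(benzyloxy)-2-[2-(benzyloxy)-4-hydroxyphenyl]-6-iodo-4H-chromen-4-one | O=c1cc(-c2ccc(O)cc2OCc2ccccc2)oc2cc(OCc3ccccc3)c(I)c(OCc3ccccc3)c12 | intermediate
17 | 2-methylbut-3-yn-2-ol | CC(C)(O)C#C | starting material
18 | 5,7-bis(benzyloxy)-2-[2-(benzyloxy)-4-hydroxyphenyl]-6-(3-hydroxy-3-methylbut-1-yn-1-yl)-4H-chromen-4-one | CC(C)(O)C#Cc1c(OCc2ccccc2)cc2oc(-c3ccc(O)cc3OCc3ccccc3)cc(=O)c2c1OCc1ccccc1 | intermediate
19 | 5,7-dihydroxy-2-(2,4-dihydroxyphenyl)-6-(3-hydroxy-3-methylbutyl)-4H-chromen-4-one | CC(C)(O)CCc1c(O)cc2oc(-c3ccc(O)cc3O)cc(=O)c2c1O | target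

## Step count and least certain steps

Total step count: 12. Longest linear sequence: 10 steps (steps 1 to 7, then 10 to 12). The diene branch (steps 8 and 9) joins at step 10.

**Step 10 (key step, the one step without direct precedent).**
- The most likely failure is insufficient dienophilicity of the donor-substituted alkyne, so that thermal silyl migration and decomposition of the diene outrun cycloaddition.
- A second risk is conjugate addition of the silyl dienol ether to C2 of the pyranone in place of cycloaddition.
- A third is cycloaddition with the reverse orientation.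
- Fallback in known chemistry, setting out from 2 and returning at 19: Claisen–Schmidt condensation of 2 with commercial 2,4-bis(benzyloxy)benzaldehyde (KOH, EtOH) should give (E)-1-[4-(benzyloxy)-2,6-dihydroxyphenyl]-3-[2,4-bis(benzyloxy)phenyl]prop-2-en-1-one F1. Oxidative cyclization (I2 cat., DMSO, 120 °C) should give 7-(benzyloxy)-2-[2,4-bis(benzyloxy)phenyl]-5-hydroxy-4H-chromen-4-one F2. Iodination as in step 3, with a reagent that attacks free phenols and not aryl ethers, should give 7-(benzyloxy)-2-[2,4-bis(benzyloxy)phenyl]-5-hydroxy-6-iodo-4H-chromen-4-one F3. Benzylation as in step 4 should give 5,7-bis(benzyloxy)-2-[2,4-bis(benzyloxy)phenyl]-6-iodo-4H-chromen-4-one F4. Sonogashira coupling with 17 as in step 11 should give 5,7-bis(benzyloxy)-2-[2,4-bis(benzyloxy)phenyl]-6-(3-hydroxy-3-methylbut-1-yn-1-yl)-4H-chromen-4-one F5, and hydrogenation as in step 12 should give 19.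

**Step 7.**
- Methoxide may add to C2 of the aldehyde-activated pyranone and open the ring, or add across the newly formed, acceptor-conjugated alkyne.
- Fallback, setting out from 9 and returning at 10: Stork–Zhao olefination with Ph3P=CHI (from (iodomethyl)triphenylphosphonium iodide and NaN(SiMe3)2, THF, −78 °C) should give 5,7-bis(benzyloxy)-6-iodo-2-[(Z)-2-iodoethenyl]-4H-chromen-4-one F6. Anti-elimination of hydrogen iodide with n-Bu4NF in DMF should then give 10 without any alkoxide.

**Step 1.**
- Over-alkylation at a second hydroxyl and C-benzylation of the phloroglucinol nucleus may erode the supply of the mono-ether.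
- Fallback, setting out from 1 and returning at 5: twofold benzylation (BnBr 2.2 equiv, K2CO3, DMF), which stops at the chelated hydroxyl, should give 1-[2,4-bis(benzyloxy)-6-hydroxyphenyl]ethanone F7. Condensation with 3 and cyclization as in step 2 should give ethyl 5,7-bis(benzyloxy)-4-oxo-4H-chromene-2-carboxylate F8. Chelation-controlled cleavage of the benzyl ether next to the carbonyl (MgBr2·OEt2, toluene–Et2O, 80 °C) should give 5.

**Step 11.**
- Coupling at the doubly ortho-substituted, electron-rich C6 may be slow, so that copper-mediated oxidative dimerization of 17 and reductive loss of iodine compete.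
- Fallback, setting out from 16 and returning at 19: a Heck reaction of 16 with commercial 2-methylbut-3-en-2-ol (Pd(OAc)2, n-Bu4NCl, NaHCO3, DMF, 90 °C) uses no copper and no alkyne. It should give 5,7-bis(benzyloxy)-2-[2-(benzyloxy)-4-hydroxyphenyl]-6-[(E)-3-hydroxy-3-methylbut-1-en-1-yl]-4H-chromen-4-one F9, which hydrogenation as in step 12 should convert to 19.

## Further compounds

F1 | step 10 | (E)-1-[4-(benzyloxy)-2,6-dihydroxyphenyl]-3-[2,4-bis(benzyloxy)phenyl]prop-2-en-1-one | O=C(/C=C/c1ccc(OCc2ccccc2)cc1OCc1ccccc1)c1c(O)cc(OCc2ccccc2)cc1O
F2 | step 10 | 7-(benzyloxy)-2-[2,4-bis(benzyloxy)phenyl]-5-hydroxy-4H-chromen-4-one | O=c1cc(-c2ccc(OCc3ccccc3)cc2OCc2ccccc2)oc2cc(OCc3ccccc3)cc(O)c12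
F3 | step 10 | 7-(benzyloxy)-2-[2,4-bis(benzyloxy)phenyl]-5-hydroxy-6-iodo-4H-chromen-4-one | O=c1cc(-c2ccc(OCc3ccccc3)cc2OCc2ccccc2)oc2cc(OCc3ccccc3)c(I)c(O)c12
F4 | step 10 | 5,7-bis(benzyloxy)-2-[2,4-bis(benzyloxy)phenyl]-6-iodo-4H-chromen-4-one | O=c1cc(-c2ccc(OCc3ccccc3)cc2OCc2ccccc2)oc2cc(OCc3ccccc3)c(I)c(OCc3ccccc3)c12
F5 | step 10 | 5,7-bis(benzyloxy)-2-[2,4-bis(benzyloxy)phenyl]-6-(3-hydroxy-3-methylbut-1-yn-1-yl)-4H-chromen-4-one | CC(C)(O)C#Cc1c(OCc2ccccc2)cc2oc(-c3ccc(OCc4ccccc4)cc3OCc3ccccc3)cc(=O)c2c1OCc1ccccc1
F6 | step 7 | 5,7-bis(benzyloxy)-6-iodo-2-[(Z)-2-iodoethenyl]-4H-chromen-4-one | I/C=C\c1cc(=O)c2c(OCc3ccccc3)c(I)c(OCc3ccccc3)cc2o1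
F7 | step 1 | 1-[2,4-bis(benzyloxy)-6-hydroxyphenyl]ethanone | CC(=O)c1c(O)cc(OCc2ccccc2)cc1OCc1ccccc1
F8 | step 1 | ethyl 5,7-bis(benzyloxy)-4-oxo-4H-chromene-2-carboxylate | CCOC(=O)c1cc(=O)c2c(OCc3ccccc3)cc(OCc3ccccc3)cc2o1
F9 | step 11 | 5,7-bis(benzyloxy)-2-[2-(benzyloxy)-4-hydroxyphenyl]-6-[(E)-3-hydroxy-3-methylbut-1-en-1-yl]-4H-chromen-4-one | CC(C)(O)/C=C/c1c(OCc2ccccc2)cc2oc(-c3ccc(O)cc3OCc3ccccc3)cc(=O)c2c1OCc1ccccc1
A1 | alternative 1 | methyl 2-[3-methyl-3-(triethylsilyloxy)butyl]-3-oxo-4-{6-[2,4-bis(benzyloxy)phenyl]-4-oxo-4H-pyran-2-yl}butanoate (racemic) | COC(=O)C(CCC(C)(C)O[Si](CC)(CC)CC)C(=O)Cc1cc(=O)cc(-c2ccc(OCc3ccccc3)cc2OCc2ccccc2)o1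
A2 | alternative 1 | 5,7-dihydroxy-6-[3-methyl-3-(triethylsilyloxy)butyl]-2',4'-bis(benzyloxy)flavone | CC(C)(O[Si](CC)(CC)CC)CCc1c(O)cc2oc(-c3ccc(OCc4ccccc4)cc3OCc3ccccc3)cc(=O)c2c1O
A3 | alternative 2 | (Z)-3-[3,5-bis(benzyloxy)phenoxy]-3-[2,4-bis(benzyloxy)phenyl]prop-2-enoic acid | OC(=O)/C=C(\Oc1cc(OCc2ccccc2)cc(OCc2ccccc2)c1)c1ccc(OCc2ccccc2)cc1OCc1ccccc1
A4 | alternative 2 | 5,7,2',4'-tetrakis(benzyloxy)flavone | O=c1cc(-c2ccc(OCc3ccccc3)cc2OCc2ccccc2)oc2cc(OCc3ccccc3)cc(OCc3ccccc3)c12
A5 | alternative 3 | 2-[2,4-bis(benzyloxy)phenyl]-6-(2-diazoacetyl)-4H-pyran-4-one | [N-]=[N+]=CC(=O)c1cc(=O)cc(-c2ccc(OCc3ccccc3)cc2OCc2ccccc2)o1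
A6 | alternative 3 | triisopropyl{[5-methyl-5-(triethylsilyloxy)hex-1-yn-1-yl]oxy}silane | CC[Si](CC)(CC)OC(C)(C)CCC#CO[Si](C(C)C)(C(C)C)C(C)C
A7 | alternative 3 | 5-hydroxy-7-(triisopropylsilyloxy)-6-[3-methyl-3-(triethylsilyloxy)butyl]-2',4'-bis(benzyloxy)flavone | CC(C)(O[Si](CC)(CC)CC)CCc1c(O[Si](C(C)C)(C(C)C)C(C)C)cc2oc(-c3ccc(OCc4ccccc4)cc3OCc3ccccc3)cc(=O)c2c1O
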